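The lactone ring (ring B) is opened last-but-one: the target comes from hydrogenolysis of three benzyl ethers, and the lactone C–O bond comes from acid-promoted closure of an open hydroxy amide with loss of diisopropylamine.
Key disconnection, both C–C bonds of ring B at once: C3–C4 and C1–C8a, leading to an O-alkyl N,N-diisopropylcarbamate (C3 as carbanion, C1 as acyl donor) and a 2-bromobenzyl bromide (C4 as electrophile, C8a as aryllithium), joined in a one-pot anionic (3+3) union.
Enabling feature: in ring B the O2–C1(=O) unit lies between C3–H and the ring A carbon C8a; written as a carbamate, this one group directs and configurationally anchors lithiation at C3 under (−)-sparteine and then hands C1 to C8a, while C4 and C8a are 1,3-related on ring A.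
Fragments: the carbamate from 5-chloropentan-1-ol and (S)-epichlorohydrin (source of the remote carbinol C6′); the dibromide from 3,5-bis(benzyloxy)benzyl bromide, whose two ring positions next to the CH2 are equivalent.
Ring order: ring A (the resorcinol ring) is bought intact; ring B is the only ring made, its two C–C bonds in the key step and its C–O bond one step later.

Key step: step 6

Remark: locants follow isochroman-1-one numbering (C1 carbonyl carbon, O2, C3, C4, C4a, C5–C8, C8a); C6′ is the side-chain carbinol carbon. The target is (3R,6′S), as read from the SMILES.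

Step 1
Reactants: 1 5-chloropentan-1-ol
Product: 2 5-chloropentyl N,N-di(propan-2-yl)carbamate
Conditions: iPr2NCOCl, Et3N, CH2Cl2, reflux
Reagents that add atoms: N,N-diisopropylcarbamoyl chloride, CC(C)N(C(C)C)C(Cl)=O
Why: O-carbamoylation of the primary alcohol by acyl substitution with Et3N as HCl scavenger; the primary chloride is inert under these conditions.

Step 2
Reactants: 3 (S)-epichlorohydrin
Product: 5 (S)-1,2-epoxyheptane, via chlorohydrin 4 (not isolated)
Conditions: n-BuMgCl, CuI (cat.), THF, −40 °C; then NaOH (aq), 0 °C → rt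
Reagents that add atoms: butylmagnesium chloride, CCCC[Mg]Cl
Why: CuI-catalysed Grignard opening of the epoxide at its CH2 terminus, then hydroxide-induced intramolecular Williamson closure at the CH2Cl carbon, moves the oxirane without touching the stereocentre, so the (S) configuration of 3 is carried into 5.

Step 3
Reactants: 2 5-chloropentyl N,N-di(propan-2-yl)carbamate; 5 (S)-1,2-epoxyheptane
Product: 7 (7S)-7-hydroxydodecyl N,N-di(propan-2-yl)carbamate, via alkylmagnesium chloride 6 (not isolated)
Conditions: Mg, I2 (cat.), THF, 55 °C; then CuI (cat.), 5, −30 → 0 °C; then H2O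
Reagents that add atoms: none
Why: Grignard formation from the primary chloride (the hindered diisopropylcarbamate resists organomagnesium attack) and CuI-catalysed SN2 opening of the terminal epoxide at CH2 should give the secondary alcohol with the stereocentre of 5 unchanged.

Step 4
Reactants: 7 (7S)-7-hydroxydodecyl N,N-di(propan-2-yl)carbamate
Product: 8 (7S)-7-(benzyloxy)dodecyl N,N-di(propan-2-yl)carbamate
Conditions: NaH, BnBr, Bu4NI (cat.), THF–DMF, 0 °C → rt
Reagents that add atoms: benzyl bromide, BrCc1ccccc1
Why: Williamson etherification of the secondary alkoxide; the benzyl ether should survive the alkyllithium chemistry of step 6 and leaves together with the phenol benzyl groups in step 8.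

Step 5
Reactants: 9 1,3-bis(benzyloxy)-5-(bromomethyl)benzene
Product: 10 1,5-bis(benzyloxy)-2-bromo-3-(bromomethyl)benzene
Conditions: NBS (1.0 equiv), MeCN, 0 °C → rt, dark
Reagents that add atoms: N-bromosuccinimide, O=C1CCC(=O)N1Br
Why: Electrophilic aromatic bromination of the activated resorcinol diether under polar, non-radical conditions should go ortho to the CH2Br group and para to a benzyloxy group (the two such positions are equivalent, the site between the two ethers is more hindered), with one equivalent of NBS limiting it to monobromination.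

Step 6
Reactants: 8 (7S)-7-(benzyloxy)dodecyl N,N-di(propan-2-yl)carbamate; 10 1,5-bis(benzyloxy)-2-bromo-3-(bromomethyl)benzene
Product: 14 2,4-bis(benzyloxy)-6-[(2R,8S)-8-(benzyloxy)-2-hydroxytridecyl]-N,N-di(propan-2-yl)benzamide, via lithio carbamate 11 (not isolated), via bromo carbamate 12 (not isolated), via aryllithium 13 (not isolated)
Conditions: 8 (1.3 equiv), s-BuLi (1.25 equiv), (−)-sparteine (1.3 equiv), Et2O, −78 °C, 5 h; then 10 (1.0 equiv), −78 °C; then t-BuLi (2.2 equiv), −78 → 0 °C; then H2O
Reagents that add atoms: none
Why: s-BuLi/(−)-sparteine removes the pro-S hydrogen next to the carbamate oxygen of 8 (Hoppe asymmetric deprotonation) to give the chelated, configurationally stable lithio carbamate 11, which displaces the benzylic bromide of 10 with retention and so forms the C3–C4 bond of 12. t-BuLi then exchanges the ring bromine, and aryllithium 13 adds to the carbamate carbonyl held three atoms away; the tetrahedral intermediate expels the C3 alkoxide, so the carbamoyl carbon ends on C8a (C1–C8a bond; Parham-type cyclization, anionic Fries-type 1,5 O→C carbamoyl shift). The closest known reaction types are the alkylation of sparteine-complexed lithiated O-alkyl carbamates with alkyl halides and the intramolecular transfer of O-carbamoyl groups to aryllithiums. The carbonyl attack closes a six-membered ring in the 6-exo-trig mode, but this ring reopens on loss of the alkoxide, so the isolated product should be the open hydroxy amide and ring B is closed for good in step 7 (any lactone 15 formed directly would simply be carried on). The new stereocentre C3 (R) is set by reagent control, (−)-sparteine selecting the pro-S hydrogen and the electrophile entering with retention, the remote C6′ centre being too far away to interfere. The step needs displacement at the benzylic CH2Br to outrun bromine–lithium exchange at the aryl bromide, which the weakly basic, internally chelated alkyllithium in Et2O at −78 °C and the high SN2 reactivity of the benzylic bromide should secure, and it needs acylation at C8a only, which the position of the bromine fixes.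

Step 7
Reactants: 14 2,4-bis(benzyloxy)-6-[(2R,8S)-8-(benzyloxy)-2-hydroxytridecyl]-N,N-di(propan-2-yl)benzamide
Product: 15 (3R)-6,8-bis(benzyloxy)-3-[(6S)-6-(benzyloxy)undecyl]-3,4-dihydro-1H-isochromen-1-one
Conditions: TsOH·H2O (1.5 equiv), toluene, 90 °C
Reagents that add atoms: none
Why: Acid-promoted intramolecular alcoholysis of the twisted 2,6-disubstituted tertiary benzamide by the neighbouring secondary hydroxyl (lactonization, 6-exo-trig acyl substitution) is driven by protonation of the departing diisopropylamine; C3 reacts through its oxygen, so its configuration is retained.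

Step 8
Reactants: 15 (3R)-6,8-bis(benzyloxy)-3-[(6S)-6-(benzyloxy)undecyl]-3,4-dihydro-1H-isochromen-1-one
Product: 16 (3R)-6,8-dihydroxy-3-[(6S)-6-hydroxyundecyl]-3,4-dihydro-1H-isochromen-1-one
Conditions: H2 (1 atm), Pd/C, EtOAc–MeOH, rt
Reagents that add atoms: none
Why: Catalytic hydrogenolysis should cleave the two aryl benzyl ethers and the alkyl benzyl ether, while the lactone (its C3–O bond is homobenzylic, not benzylic) and both stereocentres stay untouched.

Compound list
1 | 5-chloropentan-1-ol | OCCCCCCl | starting material
2 | 5-chloropentyl N,N-di(propan-2-yl)carbamate | CC(C)N(C(C)C)C(=O)OCCCCCCl | intermediate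
3 | (S)-epichlorohydrin, (2S)-2-(chloromethyl)oxirane | ClC[C@@H]1CO1 | starting material
4 | (2S)-1-chloroheptan-2-ol (formed as its magnesium alkoxide) | CCCCC[C@H](O)CCl | intermediate
5 | (S)-1,2-epoxyheptane, (2S)-2-pentyloxirane | CCCCC[C@H]1CO1 | intermediate
6 | {5-[(dipropan-2-ylcarbamoyl)oxy]pentyl}magnesium chloride | CC(C)N(C(C)C)C(=O)OCCCCC[Mg]Cl | intermediate
7 | (7S)-7-hydroxydodecyl N,N-di(propan-2-yl)carbamate | CCCCC[C@H](O)CCCCCCOC(=O)N(C(C)C)C(C)C | intermediate
8 | (7S)-7-(benzyloxy)dodecyl N,N-di(propan-2-yl)carbamate | CCCCC[C@H](OCc1ccccc1)CCCCCCOC(=O)N(C(C)C)C(C)C | intermediate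
9 | 1,3-bis(benzyloxy)-5-(bromomethyl)benzene (3,5-bis(benzyloxy)benzyl bromide) | BrCc1cc(OCc2ccccc2)cc(OCc2ccccc2)c1 | starting material
10 | 1,5-bis(benzyloxy)-2-bromo-3-(bromomethyl)benzene | BrCc1cc(OCc2ccccc2)cc(OCc2ccccc2)c1Br | intermediate
11 | (1S,7S)-7-(benzyloxy)-1-lithiododecyl N,N-di(propan-2-yl)carbamate, as its (−)-sparteine complex | CCCCC[C@H](OCc1ccccc1)CCCCC[C@@H](OC(=O)N(C(C)C)C(C)C)[Li] | intermediate
12 | (2R,8S)-8-(benzyloxy)-1-[3,5-bis(benzyloxy)-2-bromophenyl]tridecan-2-yl N,N-di(propan-2-yl)carbamate | CCCCC[C@H](OCc1ccccc1)CCCCC[C@@H](OC(=O)N(C(C)C)C(C)C)Cc1cc(OCc2ccccc2)cc(OCc2ccccc2)c1Br | intermediate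
13 | (2R,8S)-8-(benzyloxy)-1-[3,5-bis(benzyloxy)-2-lithiophenyl]tridecan-2-yl N,N-di(propan-2-yl)carbamate | CCCCC[C@H](OCc1ccccc1)CCCCC[C@@H](OC(=O)N(C(C)C)C(C)C)Cc1cc(OCc2ccccc2)cc(OCc2ccccc2)c1[Li] | intermediate
14 | 2,4-bis(benzyloxy)-6-[(2R,8S)-8-(benzyloxy)-2-hydroxytridecyl]-N,N-di(propan-2-yl)benzamide | CCCCC[C@H](OCc1ccccc1)CCCCC[C@@H](O)Cc1cc(OCc2ccccc2)cc(OCc2ccccc2)c1C(=O)N(C(C)C)C(C)C | intermediate
15 | (3R)-6,8-bis(benzyloxy)-3-[(6S)-6-(benzyloxy)undecyl]-3,4-dihydro-1H-isochromen-1-one | CCCCC[C@H](OCc1ccccc1)CCCCC[C@@H]1Cc2cc(OCc3ccccc3)cc(OCc3ccccc3)c2C(=O)O1 | intermediate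
16 | (3R)-6,8-dihydroxy-3-[(6S)-6-hydroxyundecyl]-3,4-dihydro-1H-isochromen-1-one | CCCCC[C@H](O)CCCCC[C@@H]1Cc2cc(O)cc(O)c2C(=O)O1 | target

Total step count: 8.
Longest linear sequence: 6 steps (steps 1, 3, 4, 6, 7, 8; equally 2, 3, 4, 6, 7, 8).

Steps most likely to fail

1. Step 6. The lithio carbamate may transfer an electron to the dibromide, or exchange bromine with it, instead of displacing the benzylic bromide, which would give Wurtz-type coupling and erode the C3 configuration. The alkyllithiums may also deprotonate a benzyloxy methylene, and the aryllithium may abstract such a proton before it acylates. Fallback (lithiation–borylation, then carbonylation; sets out from 8 and 9, returns at 15): bromide 9 is borylated (B2pin2, KOAc, Pd(dba)2, P(4-MeOC6H4)3, toluene, 50 °C) to the benzylic pinacol boronate F1. Carbamate 8 is lithiated exactly as in step 6 and trapped with F1 at −78 °C. Warming with MgBr2·OEt2 triggers the 1,2-metallate shift (benzyl migrates with inversion at carbon, the carbamate leaves) and should give the secondary boronic ester F2. Oxidation (NaOH, H2O2, THF, 0 °C) with retention should give the open-chain alcohol F3, which has the same (R) carbinol configuration as 14. NBS (MeCN, 0 °C) should then brominate a ring position next to the side chain to give the bromo alcohol F4. Carbonylative lactonization (Pd(OAc)2, 1,3-bis(diphenylphosphino)propane, CO 1 atm, Et3N, DMF, 100 °C) closes ring B to 15; in this variant the lactone carbonyl comes from CO, and no organolithium ever meets a benzylic or aryl bromide.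

2. Step 7. The hindered amide may resist alcoholysis, and prolonged hot acid may strip the benzyl ether next to the carbonyl or cause elimination at C3–C4. Fallback (alkylative amide activation; sets out from 14, returns at 15): MeOTf (1.1 equiv) with 2,6-di-tert-butylpyridine in CH2Cl2 at 0 °C should methylate the amide oxygen to the O-methyl imidate triflate F5. Its activated carbon is captured by the neighbouring hydroxyl, and aqueous NaHCO3 work-up releases diisopropylamine and methanol to leave lactone 15 without strong acid or heat.

3. Step 3. Magnesium insertion into the primary chloride may be sluggish or lead to Wurtz dimerization, and magnesium halide may open the epoxide to a halohydrin instead of the copper-mediated C–C coupling. Fallback (alkynylation, then hydrogenation; sets out from 5, returns at 7): commercial pent-4-yn-1-ol is carbamoylated as in step 1 to the alkynyl carbamate F6. Deprotonation (n-BuLi, THF, −78 °C) and BF3·OEt2-promoted opening of epoxide 5 at its CH2 terminus should give the homopropargylic alcohol F7 with the stereocentre untouched. Hydrogenation (H2, Pd/C, EtOAc) saturates the alkyne to 7.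

Further compounds
F1 | step 6 | 2-[3,5-bis(benzyloxy)benzyl]-4,4,5,5-tetramethyl-1,3,2-dioxaborolane | CC1(C)OB(Cc2cc(OCc3ccccc3)cc(OCc3ccccc3)c2)OC1(C)C
F2 | step 6 | 2-[(2R,8S)-8-(benzyloxy)-1-[3,5-bis(benzyloxy)phenyl]tridecan-2-yl]-4,4,5,5-tetramethyl-1,3,2-dioxaborolane | CCCCC[C@H](OCc1ccccc1)CCCCC[C@@H](B1OC(C)(C)C(C)(C)O1)Cc1cc(OCc2ccccc2)cc(OCc2ccccc2)c1
F3 | step 6 | (2R,8S)-8-(benzyloxy)-1-[3,5-bis(benzyloxy)phenyl]tridecan-2-ol | CCCCC[C@H](OCc1ccccc1)CCCCC[C@@H](O)Cc1cc(OCc2ccccc2)cc(OCc2ccccc2)c1
F4 | step 6 | (2R,8S)-8-(benzyloxy)-1-[3,5-bis(benzyloxy)-2-bromophenyl]tridecan-2-ol | CCCCC[C@H](OCc1ccccc1)CCCCC[C@@H](O)Cc1cc(OCc2ccccc2)cc(OCc2ccccc2)c1Br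
F5 | step 7 | {2,4-bis(benzyloxy)-6-[(2R,8S)-8-(benzyloxy)-2-hydroxytridecyl]phenyl}(methoxy)-N,N-di(propan-2-yl)methaniminium trifluoromethanesulfonate | CCCCC[C@H](OCc1ccccc1)CCCCC[C@@H](O)Cc1cc(OCc2ccccc2)cc(OCc2ccccc2)c1C(OC)=[N+](C(C)C)C(C)C.[O-]S(=O)(=O)C(F)(F)F
F6 | step 3 | pent-4-yn-1-yl N,N-di(propan-2-yl)carbamate | C#CCCCOC(=O)N(C(C)C)C(C)C
F7 | step 3 | (7S)-7-hydroxydodec-4-yn-1-yl N,N-di(propan-2-yl)carbamate | CCCCC[C@H](O)CC#CCCCOC(=O)N(C(C)C)C(C)C
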